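**Retrosynthetic overview**
1. Target 28 ⇐ PMB removal and acetylation ⇐ 9-ketone 23 ⇐ axial cuprate addition of isopropenyl at C7 of the trans-fused enone 21.
2. Ring A (formed second) ⇐ ring-closing metathesis making C3=C4 from a C5 isopropenyl group and a C2 vinyl carbinol arm (enone 20).
3. C1/C2 ⇐ reagent-controlled anti γ-boryl allylboration of aldehyde 8; C5 ⇐ 1,6-cuprate addition to the cyclohexa-2,4-dienone 16.
4. Ring B (formed first) and the quaternary C10 ⇐ auxiliary-controlled Birch reduction–alkylation of 2-methoxybenzamide 3, with 4-methoxybenzyl chloromethyl ether supplying C14; the arene carbons become C5–C10.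

Assumption: eudesmane numbering is used for positions (CH2OH = C14), and the Birch alkylation is taken to follow the chelated-enolate model (electrophile enters anti to the CH2OMe arm); the auxiliary enantiomer is chosen to deliver 10S in 6.

**Route**

Step 1
Reactants: 1 2-methoxybenzoyl chloride; 2 2-(methoxymethyl)pyrrolidine (one antipode, chosen for the C10 configuration of 6)
Product: 3 (2-methoxyphenyl)[2-(methoxymethyl)pyrrolidin-1-yl]methanone
Conditions: Et3N, CH2Cl2, 0 °C to rt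
Reagents that add atoms: none
Why: Schotten–Baumann-type N-acylation of a secondary amine by an aroyl chloride; no new stereocentre is formed.

Step 2
Reactants: 3 (2-methoxyphenyl)[2-(methoxymethyl)pyrrolidin-1-yl]methanone; 4 4-methoxybenzyl chloromethyl ether
Product: 6 [(1S)-2-methoxy-1-{[(4-methoxybenzyl)oxy]methyl}cyclohexa-2,5-dien-1-yl][2-(methoxymethyl)pyrrolidin-1-yl]methanone, via potassium enolate 5 (not isolated)
Conditions: K (2.2 equiv), t-BuOH (1 equiv), NH3/THF, −78 °C; piperylene; NH3 removed; 4, THF, −78 to 0 °C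
Reagents that add atoms: none
Why: Schultz-type asymmetric Birch reduction–alkylation, in which the arene is reduced to the potassium-chelated amide enolate (para protonation by t-BuOH) and the α-chloro ether alkylates the ipso carbon on the face anti to the CH2OMe arm of the auxiliary, breaking aromaticity and setting the quaternary C10 (S here, by choice of the auxiliary enantiomer).

Step 3
Reactants: 6 [(1S)-2-methoxy-1-{[(4-methoxybenzyl)oxy]methyl}cyclohexa-2,5-dien-1-yl][2-(methoxymethyl)pyrrolidin-1-yl]methanone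
Product: 8 (1S)-2-methoxy-1-{[(4-methoxybenzyl)oxy]methyl}cyclohexa-2,5-diene-1-carbaldehyde, via zirconium hemiaminal 7 (not isolated)
Conditions: Cp2Zr(H)Cl (1.8 equiv), THF, rt, 30 min; then H2O, silica gel
Reagents that add atoms: none
Why: Partial reduction of a tertiary amide with the Schwartz reagent stops at a stable zirconated hemiaminal that releases the aldehyde and the auxiliary on hydrolysis, leaving the enol ether, the PMB ether and C10 untouched.

Step 4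
Reactants: 8 (1S)-2-methoxy-1-{[(4-methoxybenzyl)oxy]methyl}cyclohexa-2,5-diene-1-carbaldehyde; 9 allenylboronic acid pinacol ester
Product: 12 (1R,2S)-1-[(1R)-2-methoxy-1-{[(4-methoxybenzyl)oxy]methyl}cyclohexa-2,5-dien-1-yl]but-3-ene-1,2-diol, via allylborane 10 (not isolated), via boron adduct 11 (not isolated)
Conditions: (−)-Ipc2BH [from (+)-α-pinene], 9, Et2O, −25 to 0 °C; then 8, −78 °C; then NaOH, H2O2, 0 °C to rt
Reagents that add atoms: hydrogen peroxide, OO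
Why: Brown-type γ-boryl allylboration, in which the (E)-γ-borylallyl-diisopinocampheylborane adds through a chair Zimmerman–Traxler transition state (anti relationship) to the Si face of the aldehyde (reagent control, as for (−)-Ipc2B allyl reagents with aliphatic aldehydes), and C–B oxidation with retention gives the anti diol with C1 (R) and C2 (S).

Step 5
Reactants: 12 (1R,2S)-1-[(1R)-2-methoxy-1-{[(4-methoxybenzyl)oxy]methyl}cyclohexa-2,5-dien-1-yl]but-3-ene-1,2-diol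
Product: 13 (1R,2S)-2-[(tert-butyldimethylsilyl)oxy]-1-[(1R)-2-methoxy-1-{[(4-methoxybenzyl)oxy]methyl}cyclohexa-2,5-dien-1-yl]but-3-en-1-ol
Conditions: TBSCl (1.1 equiv), imidazole, DMF, 0 °C
Reagents that add atoms: tert-butyldimethylsilyl chloride, CC(C)(C)[Si](C)(C)Cl
Why: Selective silylation, since the allylic C2 hydroxyl is far more accessible than the neopentyl C1 hydroxyl next to the quaternary carbon; no stereocentre is touched.

Step 6
Reactants: 13 (1R,2S)-2-[(tert-butyldimethylsilyl)oxy]-1-[(1R)-2-methoxy-1-{[(4-methoxybenzyl)oxy]methyl}cyclohexa-2,5-dien-1-yl]but-3-en-1-ol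
Product: 14 (1R,2S)-2-[(tert-butyldimethylsilyl)oxy]-1-[(1R)-2-methoxy-1-{[(4-methoxybenzyl)oxy]methyl}cyclohexa-2,5-dien-1-yl]but-3-en-1-yl 3-methylbutanoate
Conditions: isovaleryl chloride (3 equiv), pyridine, DMAP (cat.), CH2Cl2, 0 to 40 °C
Reagents that add atoms: 3-methylbutanoyl chloride, CC(C)CC(Cl)=O
Why: DMAP-catalysed acylation of the remaining hindered secondary alcohol installs the C1 isovalerate before any other hydroxyl is free, with retention at C1.

Step 7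
Reactants: 14 (1R,2S)-2-[(tert-butyldimethylsilyl)oxy]-1-[(1R)-2-methoxy-1-{[(4-methoxybenzyl)oxy]methyl}cyclohexa-2,5-dien-1-yl]but-3-en-1-yl 3-methylbutanoate
Product: 16 (1R,2S)-2-[(tert-butyldimethylsilyl)oxy]-1-[(1R)-1-{[(4-methoxybenzyl)oxy]methyl}-6-oxocyclohexa-2,4-dien-1-yl]but-3-en-1-yl 3-methylbutanoate, via bromo ketone 15 (not isolated)
Conditions: NBS (1.05 equiv), NaHCO3, THF/H2O, −10 °C; then DBU, CH2Cl2, 0 °C; used at once, kept cold
Reagents that add atoms: water, O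
Why: Bromohydration of the electron-rich methyl enol ether gives the α-bromo ketone, and E2 dehydrobromination toward the allylic C7–H gives the 6,6-disubstituted cyclohexa-2,4-dienone, which cannot aromatise because C10 is quaternary (kept cold to avoid Diels–Alder reactions of the dienone).

Step 8
Reactants: 16 (1R,2S)-2-[(tert-butyldimethylsilyl)oxy]-1-[(1R)-1-{[(4-methoxybenzyl)oxy]methyl}-6-oxocyclohexa-2,4-dien-1-yl]but-3-en-1-yl 3-methylbutanoate; 17 isopropenylmagnesium bromide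
Product: 20 (1R,2S)-2-[(tert-butyldimethylsilyl)oxy]-1-[(1R,6R)-1-{[(4-methoxybenzyl)oxy]methyl}-2-oxo-6-(prop-1-en-2-yl)cyclohex-3-en-1-yl]but-3-en-1-yl 3-methylbutanoate, via magnesium dienolate 18 (not isolated), via deconjugated enone 19 (not isolated)
Conditions: 17 (1.3 equiv), CuBr·SMe2 (10 mol%), THF, −78 °C; aq. NH4Cl; then DBU (cat.), CH2Cl2, rt
Reagents that add atoms: none
Why: Copper-catalysed 1,6-conjugate addition of the alkenyl Grignard to the diene terminus C5, on the face anti to the branched acyloxy side chain on C10 (isopropenyl trans to C1, cis to C14; C5 R), followed by base-mediated conjugation of the β,γ-enone.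

Step 9
Reactants: 20 (1R,2S)-2-[(tert-butyldimethylsilyl)oxy]-1-[(1R,6R)-1-{[(4-methoxybenzyl)oxy]methyl}-2-oxo-6-(prop-1-en-2-yl)cyclohex-3-en-1-yl]but-3-en-1-yl 3-methylbutanoate
Product: 21 (1R,2S,4aR,8aR)-2-[(tert-butyldimethylsilyl)oxy]-8a-{[(4-methoxybenzyl)oxy]methyl}-4-methyl-8-oxo-1,2,4a,5,8,8a-hexahydronaphthalen-1-yl 3-methylbutanoate
Conditions: second-generation Grubbs catalyst RuCl2(=CHPh)(PCy3)(H2IMes) (5 mol%), toluene, 80 °C
Reagents that add atoms: none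
Why: Ring-closing metathesis between the vinyl group and the 1,1-disubstituted isopropenyl group forms the trisubstituted C3=C4 alkene of ring A, and because the two arms are trans on ring B the decalin is trans-fused with no stereocentre altered.

Step 10
Reactants: 21 (1R,2S,4aR,8aR)-2-[(tert-butyldimethylsilyl)oxy]-8a-{[(4-methoxybenzyl)oxy]methyl}-4-methyl-8-oxo-1,2,4a,5,8,8a-hexahydronaphthalen-1-yl 3-methylbutanoate; 17 isopropenylmagnesium bromide
Product: 23 (1R,2S,4aR,6S,8aR)-2-[(tert-butyldimethylsilyl)oxy]-8a-{[(4-methoxybenzyl)oxy]methyl}-4-methyl-8-oxo-6-(prop-1-en-2-yl)-1,2,4a,5,6,7,8,8a-octahydronaphthalen-1-yl 3-methylbutanoate, via silyl enol ether 22 (not isolated)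
Conditions: 17 (2 equiv), CuBr·SMe2 (20 mol%), TMSCl, THF, −78 °C; then 1 M HCl, 0 °C
Reagents that add atoms: none
Why: TMSCl-accelerated copper-catalysed conjugate addition, in which stereoelectronically controlled axial attack on C7 of the rigid trans-fused enone occurs on the β-face, trans to the C5 ring-A substituent and anti to the axial C14 group, giving the axial isopropenyl group (C7 S).

Step 11
Reactants: 23 (1R,2S,4aR,6S,8aR)-2-[(tert-butyldimethylsilyl)oxy]-8a-{[(4-methoxybenzyl)oxy]methyl}-4-methyl-8-oxo-6-(prop-1-en-2-yl)-1,2,4a,5,6,7,8,8a-octahydronaphthalen-1-yl 3-methylbutanoate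
Product: 25 (1R,2S,4aR,6S,8S,8aS)-2-[(tert-butyldimethylsilyl)oxy]-8-hydroxy-8a-{[(4-methoxybenzyl)oxy]methyl}-4-methyl-6-(prop-1-en-2-yl)-1,2,4a,5,6,7,8,8a-octahydronaphthalen-1-yl 3-methylbutanoate, via lithium alkoxide 24 (not isolated)
Conditions: LiBH(s-Bu)3 (1.2 equiv), THF, −78 °C; aq. NH4Cl at −78 °C
Reagents that add atoms: none
Why: Bulky-hydride ketone reduction, in which the axial β trajectory is blocked by the syn-axial isopropenyl group, so hydride enters equatorially from the α side and gives the axial 9β-alcohol (C9 S); the esters survive at −78 °C.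

Step 12
Reactants: 25 (1R,2S,4aR,6S,8S,8aS)-2-[(tert-butyldimethylsilyl)oxy]-8-hydroxy-8a-{[(4-methoxybenzyl)oxy]methyl}-4-methyl-6-(prop-1-en-2-yl)-1,2,4a,5,6,7,8,8a-octahydronaphthalen-1-yl 3-methylbutanoate
Product: 26 (1R,2S,4aR,6S,8S,8aS)-2,8-dihydroxy-8a-{[(4-methoxybenzyl)oxy]methyl}-4-methyl-6-(prop-1-en-2-yl)-1,2,4a,5,6,7,8,8a-octahydronaphthalen-1-yl 3-methylbutanoate
Conditions: HF·pyridine, THF/pyridine, 0 °C to rt
Reagents that add atoms: none
Why: Fluoride-mediated desilylation under buffered acidic conditions frees the C2 hydroxyl without acyl migration, PMB loss or change at any stereocentre.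

Step 13
Reactants: 26 (1R,2S,4aR,6S,8S,8aS)-2,8-dihydroxy-8a-{[(4-methoxybenzyl)oxy]methyl}-4-methyl-6-(prop-1-en-2-yl)-1,2,4a,5,6,7,8,8a-octahydronaphthalen-1-yl 3-methylbutanoate
Product: 27 (1R,2S,4aR,6S,8S,8aS)-2,8-diacetoxy-8a-{[(4-methoxybenzyl)oxy]methyl}-4-methyl-6-(prop-1-en-2-yl)-1,2,4a,5,6,7,8,8a-octahydronaphthalen-1-yl 3-methylbutanoate
Conditions: Ac2O (6 equiv), Et3N, DMAP, CH2Cl2, rt to 40 °C
Reagents that add atoms: acetic anhydride, CC(=O)OC(C)=O
Why: DMAP-catalysed acetylation esterifies both the allylic C2 and the hindered axial C9 hydroxyls in one operation with retention at both centres.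

Step 14
Reactants: 27 (1R,2S,4aR,6S,8S,8aS)-2,8-diacetoxy-8a-{[(4-methoxybenzyl)oxy]methyl}-4-methyl-6-(prop-1-en-2-yl)-1,2,4a,5,6,7,8,8a-octahydronaphthalen-1-yl 3-methylbutanoate
Product: 28 (1R,2S,4aR,6S,8S,8aS)-2,8-diacetoxy-8a-(hydroxymethyl)-4-methyl-6-(prop-1-en-2-yl)-1,2,4a,5,6,7,8,8a-octahydronaphthalen-1-yl 3-methylbutanoate (CNP0257109.1)
Conditions: DDQ (1.5 equiv), CH2Cl2/pH 7 phosphate buffer, 0 °C
Reagents that add atoms: none
Why: Oxidative cleavage of the 4-methoxybenzyl ether by DDQ (benzylic oxidation, then hydrolysis) frees the neopentyl C14 alcohol under neutral conditions that spare the three esters and both alkenes.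

**Compound list**

1 | 2-methoxybenzoyl chloride | COc1ccccc1C(Cl)=O | starting material
2 | 2-(methoxymethyl)pyrrolidine (one enantiomer; configuration of the auxiliary not encoded in the SMILES of 2, 3, 5–7 and F1) | COCC1CCCN1 | starting material
3 | (2-methoxyphenyl)[2-(methoxymethyl)pyrrolidin-1-yl]methanone | COc1ccccc1C(=O)N1CCCC1COC | intermediate
4 | 4-methoxybenzyl chloromethyl ether | COc1ccc(COCCl)cc1 | starting material
5 | potassium amide enolate of the 1,4-dihydrobenzamide (exocyclic enolate on the 2-methoxycyclohexa-2,5-diene ring) | COC1=CCC=CC1=C([O-])N1CCCC1COC.[K+] | intermediate (not isolated)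
6 | [(1S)-2-methoxy-1-{[(4-methoxybenzyl)oxy]methyl}cyclohexa-2,5-dien-1-yl][2-(methoxymethyl)pyrrolidin-1-yl]methanone | COC1=CCC=C[C@@]1(COCc1ccc(OC)cc1)C(=O)N1CCCC1COC | intermediate
7 | zirconium N,O-hemiaminal of 6 (O–ZrCp2Cl on the former amide carbon) | COC1=CCC=C[C@@]1(COCc1ccc(OC)cc1)C(O[Zr](Cl)(C1C=CC=C1)C1C=CC=C1)N1CCCC1COC | intermediate (not isolated)
8 | (1S)-2-methoxy-1-{[(4-methoxybenzyl)oxy]methyl}cyclohexa-2,5-diene-1-carbaldehyde | COC1=CCC=C[C@@]1(COCc1ccc(OC)cc1)C=O | intermediate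
9 | allenylboronic acid pinacol ester | C=C=CB1OC(C)(C)C(C)(C)O1 | starting material
10 | (E)-[3-(pinacolatoboryl)allyl]bis[(−)-isopinocampheyl]borane | CC1(C)OB(/C=C/CB([C@@H]2C[C@@H]3C[C@H]([C@H]2C)C3(C)C)[C@@H]2C[C@@H]3C[C@H]([C@H]2C)C3(C)C)OC1(C)C | intermediate (not isolated)
11 | allylboration adduct of 8 (C1–O–B(Ipc)2 borinate, C2–B(pin), anti) | COC1=CCC=C[C@@]1(COCc1ccc(OC)cc1)[C@@H](OB([C@@H]1C[C@@H]2C[C@H]([C@H]1C)C2(C)C)[C@@H]1C[C@@H]2C[C@H]([C@H]1C)C2(C)C)[C@@H](B1OC(C)(C)C(C)(C)O1)C=C | intermediate (not isolated)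
12 | (1R,2S)-1-[(1R)-2-methoxy-1-{[(4-methoxybenzyl)oxy]methyl}cyclohexa-2,5-dien-1-yl]but-3-ene-1,2-diol | COC1=CCC=C[C@@]1(COCc1ccc(OC)cc1)[C@@H](O)[C@@H](O)C=C | intermediate
13 | (1R,2S)-2-[(tert-butyldimethylsilyl)oxy]-1-[(1R)-2-methoxy-1-{[(4-methoxybenzyl)oxy]methyl}cyclohexa-2,5-dien-1-yl]but-3-en-1-ol | COC1=CCC=C[C@@]1(COCc1ccc(OC)cc1)[C@@H](O)[C@@H](O[Si](C)(C)C(C)(C)C)C=C | intermediate
14 | (1R,2S)-2-[(tert-butyldimethylsilyl)oxy]-1-[(1R)-2-methoxy-1-{[(4-methoxybenzyl)oxy]methyl}cyclohexa-2,5-dien-1-yl]but-3-en-1-yl 3-methylbutanoate | COC1=CCC=C[C@@]1(COCc1ccc(OC)cc1)[C@@H](OC(=O)CC(C)C)[C@@H](O[Si](C)(C)C(C)(C)C)C=C | intermediate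
15 | α-bromo ketone: (1R,2S)-1-[(1R)-3-bromo-1-{[(4-methoxybenzyl)oxy]methyl}-2-oxocyclohex-5-en-1-yl]-2-[(tert-butyldimethylsilyl)oxy]but-3-en-1-yl 3-methylbutanoate (epimers at C–Br) | O=C1C(Br)CC=C[C@@]1(COCc1ccc(OC)cc1)[C@@H](OC(=O)CC(C)C)[C@@H](O[Si](C)(C)C(C)(C)C)C=C | intermediate (not isolated)
16 | (1R,2S)-2-[(tert-butyldimethylsilyl)oxy]-1-[(1R)-1-{[(4-methoxybenzyl)oxy]methyl}-6-oxocyclohexa-2,4-dien-1-yl]but-3-en-1-yl 3-methylbutanoate | O=C1C=CC=C[C@@]1(COCc1ccc(OC)cc1)[C@@H](OC(=O)CC(C)C)[C@@H](O[Si](C)(C)C(C)(C)C)C=C | intermediate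
17 | isopropenylmagnesium bromide | CC(=C)[Mg]Br | starting material
18 | bromomagnesium dienolate from 1,6-addition (C9–OMgBr, C8=C9, C6=C7, isopropenyl at C5) | Br[Mg]OC1=CC=C[C@H](C(C)=C)[C@@]1(COCc1ccc(OC)cc1)[C@@H](OC(=O)CC(C)C)[C@@H](O[Si](C)(C)C(C)(C)C)C=C | intermediate (not isolated)
19 | β,γ-enone: (1R,2S)-2-[(tert-butyldimethylsilyl)oxy]-1-[(1R,6R)-1-{[(4-methoxybenzyl)oxy]methyl}-2-oxo-6-(prop-1-en-2-yl)cyclohex-4-en-1-yl]but-3-en-1-yl 3-methylbutanoate | O=C1CC=C[C@H](C(C)=C)[C@@]1(COCc1ccc(OC)cc1)[C@@H](OC(=O)CC(C)C)[C@@H](O[Si](C)(C)C(C)(C)C)C=C | intermediate (not isolated)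
20 | (1R,2S)-2-[(tert-butyldimethylsilyl)oxy]-1-[(1R,6R)-1-{[(4-methoxybenzyl)oxy]methyl}-2-oxo-6-(prop-1-en-2-yl)cyclohex-3-en-1-yl]but-3-en-1-yl 3-methylbutanoate | O=C1C=CC[C@H](C(C)=C)[C@@]1(COCc1ccc(OC)cc1)[C@@H](OC(=O)CC(C)C)[C@@H](O[Si](C)(C)C(C)(C)C)C=C | intermediate
21 | (1R,2S,4aR,8aR)-2-[(tert-butyldimethylsilyl)oxy]-8a-{[(4-methoxybenzyl)oxy]methyl}-4-methyl-8-oxo-1,2,4a,5,8,8a-hexahydronaphthalen-1-yl 3-methylbutanoate (trans-fused) | O=C1C=CC[C@@H]2C(C)=C[C@H](O[Si](C)(C)C(C)(C)C)[C@H](OC(=O)CC(C)C)[C@@]12COCc1ccc(OC)cc1 | intermediate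
22 | trimethylsilyl enol ether of 23 (C8–OTMS, C7=C8 in naphthalene numbering) | C[Si](C)(C)OC1=C[C@@H](C(C)=C)C[C@@H]2C(C)=C[C@H](O[Si](C)(C)C(C)(C)C)[C@H](OC(=O)CC(C)C)[C@@]12COCc1ccc(OC)cc1 | intermediate (not isolated)
23 | (1R,2S,4aR,6S,8aR)-2-[(tert-butyldimethylsilyl)oxy]-8a-{[(4-methoxybenzyl)oxy]methyl}-4-methyl-8-oxo-6-(prop-1-en-2-yl)-1,2,4a,5,6,7,8,8a-octahydronaphthalen-1-yl 3-methylbutanoate | O=C1C[C@@H](C(C)=C)C[C@@H]2C(C)=C[C@H](O[Si](C)(C)C(C)(C)C)[C@H](OC(=O)CC(C)C)[C@@]12COCc1ccc(OC)cc1 | intermediate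
24 | lithium alkoxide of 25 | [Li+].[O-][C@H]1C[C@@H](C(C)=C)C[C@@H]2C(C)=C[C@H](O[Si](C)(C)C(C)(C)C)[C@H](OC(=O)CC(C)C)[C@@]12COCc1ccc(OC)cc1 | intermediate (not isolated)
25 | (1R,2S,4aR,6S,8S,8aS)-2-[(tert-butyldimethylsilyl)oxy]-8-hydroxy-8a-{[(4-methoxybenzyl)oxy]methyl}-4-methyl-6-(prop-1-en-2-yl)-1,2,4a,5,6,7,8,8a-octahydronaphthalen-1-yl 3-methylbutanoate | O[C@H]1C[C@@H](C(C)=C)C[C@@H]2C(C)=C[C@H](O[Si](C)(C)C(C)(C)C)[C@H](OC(=O)CC(C)C)[C@@]12COCc1ccc(OC)cc1 | intermediate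
26 | (1R,2S,4aR,6S,8S,8aS)-2,8-dihydroxy-8a-{[(4-methoxybenzyl)oxy]methyl}-4-methyl-6-(prop-1-en-2-yl)-1,2,4a,5,6,7,8,8a-octahydronaphthalen-1-yl 3-methylbutanoate | O[C@H]1C[C@@H](C(C)=C)C[C@@H]2C(C)=C[C@H](O)[C@H](OC(=O)CC(C)C)[C@@]12COCc1ccc(OC)cc1 | intermediate
27 | (1R,2S,4aR,6S,8S,8aS)-2,8-diacetoxy-8a-{[(4-methoxybenzyl)oxy]methyl}-4-methyl-6-(prop-1-en-2-yl)-1,2,4a,5,6,7,8,8a-octahydronaphthalen-1-yl 3-methylbutanoate | CC(=O)O[C@H]1C[C@@H](C(C)=C)C[C@@H]2C(C)=C[C@H](OC(C)=O)[C@H](OC(=O)CC(C)C)[C@@]12COCc1ccc(OC)cc1 | intermediate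
28 | (1R,2S,4aR,6S,8S,8aS)-2,8-diacetoxy-8a-(hydroxymethyl)-4-methyl-6-(prop-1-en-2-yl)-1,2,4a,5,6,7,8,8a-octahydronaphthalen-1-yl 3-methylbutanoate; eudesmane numbering 1R,2S,5R,7S,9S,10S | C=C(C)[C@@H]1C[C@H](OC(C)=O)[C@@]2(CO)[C@H](C1)C(C)=C[C@H](OC(C)=O)[C@@H]2OC(=O)CC(C)C | target

**Step count and risk**

Total step count: 14. Longest linear sequence: 14 steps (1 to 28). Compounds 4, 9 and 17 and the reagent (−)-Ipc2BH are taken as bought.

Most likely to fail, with one fallback each: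

Step 8 (1,6-addition next to the quaternary carbon; competing 1,4-addition at C7, wrong face, or loss of dienone 16 by cycloaddition). The fallback avoids the 2,4-dienone altogether and sets out from enol ether 14. Allylic oxidation of the doubly allylic ring CH2 with (C5H5NH)2Cr2O7 and t-BuOOH in benzene gives the cross-conjugated vinylogous ester (1R,2S)-2-[(tert-butyldimethylsilyl)oxy]-1-[(1R)-2-methoxy-1-{[(4-methoxybenzyl)oxy]methyl}-4-oxocyclohexa-2,5-dien-1-yl]but-3-en-1-yl 3-methylbutanoate F3. Its only simple enone arm accepts 17 (CuBr·SMe2 cat., TMSCl, THF, −78 °C) at C5, anti to the side chain, giving the 5-isopropenyl 3-methoxycyclohexenone F4. Luche reduction (NaBH4, CeCl3·7H2O, MeOH, 0 °C) gives the allylic alcohol F5, and 1 M HCl in THF effects the Stork–Danheiser transposition. The sequence comes back to the route at enone 20.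

Step 3 (the amide sits on a quaternary carbon and may resist the Schwartz reagent). The fallback sets out from amide 6 and reduces it fully with LiH2NBH3 (THF, 0 °C to rt) to the neopentyl alcohol [(1S)-2-methoxy-1-{[(4-methoxybenzyl)oxy]methyl}cyclohexa-2,5-dien-1-yl]methanol F2. Dess–Martin periodinane with NaHCO3 in CH2Cl2 then oxidises it, and the sequence comes back at aldehyde 8.

Step 2 (the α-chloro ether may be destroyed by residual ammonia or give poor C-alkylation). The fallback sets out from benzamide 3 and traps the same Birch enolate with monomeric formaldehyde (cracked paraformaldehyde, THF, −78 °C) to give the hydroxymethyl amide [(1S)-1-(hydroxymethyl)-2-methoxycyclohexa-2,5-dien-1-yl][2-(methoxymethyl)pyrrolidin-1-yl]methanone F1. Etherification with NaH, 4-methoxybenzyl chloride and Bu4NI in DMF at 0 °C comes back to the route at 6.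

**Further compounds**

F1 | step 2 | [(1S)-1-(hydroxymethyl)-2-methoxycyclohexa-2,5-dien-1-yl][2-(methoxymethyl)pyrrolidin-1-yl]methanone | COC1=CCC=C[C@@]1(CO)C(=O)N1CCCC1COC
F2 | step 3 | [(1S)-2-methoxy-1-{[(4-methoxybenzyl)oxy]methyl}cyclohexa-2,5-dien-1-yl]methanol | COC1=CCC=C[C@@]1(COCc1ccc(OC)cc1)CO
F3 | step 8 | (1R,2S)-2-[(tert-butyldimethylsilyl)oxy]-1-[(1R)-2-methoxy-1-{[(4-methoxybenzyl)oxy]methyl}-4-oxocyclohexa-2,5-dien-1-yl]but-3-en-1-yl 3-methylbutanoate | COC1=CC(=O)C=C[C@@]1(COCc1ccc(OC)cc1)[C@@H](OC(=O)CC(C)C)[C@@H](O[Si](C)(C)C(C)(C)C)C=C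
F4 | step 8 | (1R,2S)-2-[(tert-butyldimethylsilyl)oxy]-1-[(1R,6R)-2-methoxy-1-{[(4-methoxybenzyl)oxy]methyl}-4-oxo-6-(prop-1-en-2-yl)cyclohex-2-en-1-yl]but-3-en-1-yl 3-methylbutanoate | COC1=CC(=O)C[C@H](C(C)=C)[C@@]1(COCc1ccc(OC)cc1)[C@@H](OC(=O)CC(C)C)[C@@H](O[Si](C)(C)C(C)(C)C)C=C
F5 | step 8 | (1R,2S)-2-[(tert-butyldimethylsilyl)oxy]-1-[(1R,6R)-4-hydroxy-2-methoxy-1-{[(4-methoxybenzyl)oxy]methyl}-6-(prop-1-en-2-yl)cyclohex-2-en-1-yl]but-3-en-1-yl 3-methylbutanoate (carbinol epimers) | COC1=CC(O)C[C@H](C(C)=C)[C@@]1(COCc1ccc(OC)cc1)[C@@H](OC(=O)CC(C)C)[C@@H](O[Si](C)(C)C(C)(C)C)C=C
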